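The numbers were set for the occasion; no experiment stands behind them.

If anything was worth watching in this flask, I thought, it was where the excess of second end groups went.

first end groups 0.020 M; second end groups 0.0220 M (in portions, 3); time 6.0 d; the portions of second end groups follow each other after 1.5 h, the first at the start

    first end groups + second end groups → links + by-product (k1 = 1100 /M/h)
    second end groups → decomposed reagent (k2 = 0.43 /h)
    second end groups + links → over-reaction product (k3 = 5.5 /M/h)

- which holds at 6.0 d: what has brought the reaction to rest, or that it has not come to rest (all of the first end groups has reacted / it is still moving)
- conversion of first end groups at 6.0 d
- amount of links at 6.0 d, in percent of the first end groups charged
- amount of over-reaction product at 6.0 d, in percent of the first end groups charged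

I froze the links at their full charge, which made over-reaction pseudo-first-order in second end groups, with constant 0.110 /h beside the decomposition constant 0.43 /h. The level of first end groups at which coupling equals both losses together is 4.91 × 10⁻⁴ M, hardly any of the charge. With the links frozen, the part of lost reagent that becomes over-reaction product stays constant. I call this the over-reaction share, the frozen over-reaction rate divided by the sum of that rate and decomposition: 20.4%.

Which numbers had to be good? The time hardly: decomposition by itself halves second end groups in 0.067 d, far shorter than 6.0 d. The spacing of portions never entered my reckoning, which compares rates and holds no clock. The coupling constant entered the remainder of first end groups but not the over-reaction product. The charges were delicate, since their difference, 0.00200 M, is 10.0% of the first end groups, and a slip of that size in second end groups makes twice the excess.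

Taking the lost reagent as the excess, I got over-reaction product 2.04%. Setting the excess equal to the level times the logarithm of the drop in first end groups gave conversion 98.3%, links 96.3%, and the ending all of the first end groups has reacted.

The forecast said all of the first end groups has reacted, with conversion 99%, links 97.2% and over-reaction product 1.8%, holding that “only the last stretch loses much reagent”. Its conversion stood above mine and its over-reaction product below.

The simulation gave all of the first end groups has reacted, with conversion 99.1%, links 97.2% and over-reaction product 1.82%; 0.94% of the first end groups stayed unreacted, with second end groups at 0%.

Decomposition holds over-reaction product down: without that step this flask gave 10.0% instead of 1.82%. There the share 20.4% becomes 100%, and the excess is 10.0% of the first end groups. In the neighbour charged with 0.0080 M of first end groups, the share is 9.28% and the excess 0.0140 M, which gives 16.2% over-reaction product; that neighbour gave 14.7%.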